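Start from a ratio: J over J plus D, with each column summed over a run, and take an even split of 0.5 as the zero of the scale.

| flask | E | Z | remark | time |
|---|---|---|---|---|
| theta | 0.50 M | 0.34 M | run made earlier |  |
| zeta | 0.50 M | 0.75 M | run made earlier |  |
| beta | 1 M | 0.50 M | run made earlier |  |
| flask | 0.50 M | 0.500 M |  | 15 d |

- theta (time / d: J / %, D / %): 0.833: 14, 30; 2.50: 8, 29; 4.00: 13, 34; 6.00: 12, 32; 10.0: 11, 34; 12.0: 11, 34; 15.0: 12, 27
- zeta (time / d: J / %, D / %): 2.00: 3, 11; 4.00: 7, 14; 6.00: 3, 13; 8.00: 6, 15; 10.0: 5, 11; 12.0: 6, 14; 15.0: 5, 10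
- beta (time / d: J / %, D / %): 1.25: 13, 34; 4.00: 13, 35; 8.00: 13, 32; 10.0: 11, 34; 15.0: 11, 35

(standard deviation of a reading: 2 percentage points)

- what was read earlier has a scatter of 2 percentage points, one standard deviation

- share of J in J plus D at 3.0 min
- share of J in J plus D at 5.0 h
- share of J in J plus D at 15 d
- which of J and D there is more of at 15 d

Does the ratio follow Z? Theta gives 26.9%, zeta 28.5% and beta 26.4%. Their mean, 27.3%, is the split s, the selectivity between J and D. Zeta carries 2.21 times the [Z] of theta, yet its share moves by 1.6 percentage points, against a reading scatter of 2 points.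

Does s drift in time? Theta up to 4.00 d reads 27.3%, and from 10.0 d on 26.4%. But theta's first reading, at 0.833 d, comes later than 5.0 h, so the two early answers are extrapolations.

Which product leads? The split s lies 23 points below even, which makes D over J 2.66. So commit to s at all three times, with D ahead.

The forecast gave 30% (10% to 60%), 28% (18% to 42%) and 27% (24% to 31%), with D ahead: “the ratio looks insensitive to Z and E”. At 3.0 min it stands above my s.

The flask gives 25.7%, 25.7% and 25.7%, with D ahead, 20.2% against 7.01% of the E charged.

    E → D (k = 0.730 /h)
    2 Q → X (k = 0.280 /M/h)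
    E + Z → G (k = 8.90 /M/h)
    E ⇌ Q, settled at all times (K = 1.10)
    Q → J (k = 0.230 /h)

Per unit of [E], the route to J through Q runs at 0.253 /h and the route to D at 0.73 /h, a share of 25.7%. Applied to this flask's J plus D, s gives 7.43% of J, where the flask holds 7.01%. The neighbour charged with 0.12 M of Z has 71.8% in J plus D, so s gives 19.6% of J, and that flask holds 18.5%.

All runs were generated by integration on assumed constants; noise was put on by code.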